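The eleven ring carbons and four methyls of the target are one unbroken head-to-tail farnesyl chain (C5–C10–C9–C8–C7–C6–C11–C1–C2–C3–C4; methyls on C9, C11, C4). Everything rests on disconnecting C4–C5, C5–C6 and C10–C11: an α-longipinene synthase folds (2E,6E)-farnesyl diphosphate, the acyclic precursor made from farnesol, in one cationic cascade into the cyclohexene (C5–C10), cycloheptane (C1–C6 plus C11) and cyclobutane (C5–C6–C11–C10) rings and sets all four ring stereocentres. Afterwards C7 is oxidised to the enone, one biocatalytic C–H oxidation marks C3, and the C1 oxygen, the C3 configuration and both esters follow by ketone-relayed, reagent-controlled chemistry.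

Key step: step 3

Remarks
- Numbering: C1–C11 are the ring carbons as written in the target SMILES: C1 (CH–O, tiglate), C2 (CH2), C3 (CH–O, senecioate), C4 (CMe2), C5, C6, C7 (C=O), C8, C9 (C–Me), C10, C11 (quaternary C–Me). Names ("longipin…") and descriptors of all tricyclic compounds use this numbering, not that of the natural-product literature.
- Assumption: a recombinant synthase that gives (1R,2S,7R,8R)-α-longipinene (the dextrorotatory conifer enantiomer as usually assigned; 5R,6R,10R,11S in the numbering used here) as a main product is available.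
- The diphosphate is handled as its trisammonium salt and drawn as the free acid.
- Two configurations are left open because neither survives: C3 of the hydroxylation product and the carbinol carbon of the enzyme-bound tertiary diphosphate.

Step 1
Reactants: 1 (2E,6E)-farnesol
Product: 2 (2E,6E)-farnesyl chloride
Conditions: NCS, Me2S, CH2Cl2, −30 → 0 °C
Reagents that add atoms: N-chlorosuccinimide, O=C1CCC(=O)N1Cl
Why: Corey–Kim chlorination, in which chloride displaces the alkoxysulfonium group at the primary allylic carbon in an SN2 fashion, so the 2E,6E geometry and the alkene positions should be retained and no stereocentre is involved.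

Step 2
Reactants: 2 (2E,6E)-farnesyl chloride
Product: 3 (2E,6E)-farnesyl diphosphate (trisammonium salt)
Conditions: (Bu4N)3HP2O7, MeCN, rt; then Dowex 50W-X8 (NH4+ form), aq NH4HCO3/iPrOH; cellulose chromatography, lyophilisation
Reagents that add atoms: tris(tetrabutylammonium) hydrogen diphosphate, CCCC[N+](CCCC)(CCCC)CCCC.CCCC[N+](CCCC)(CCCC)CCCC.CCCC[N+](CCCC)(CCCC)CCCC.OP(=O)([O-])OP(=O)([O-])[O-]
Why: SN2 displacement of the primary allylic chloride by the diphosphate anion (the standard diphosphorylation of allylic halides) should give the allylic diphosphate without transposition, and cation exchange supplies the water-soluble ammonium salt that the enzyme accepts.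

Step 3
Reactants: 3 (2E,6E)-farnesyl diphosphate
Product: 5 α-longipinene (5R,6R,10R,11S), via nerolidyl diphosphate 4 (not isolated)
Conditions: recombinant α-longipinene synthase (His-tagged, from E. coli), MgCl2, HEPES pH 7.5, DTT, glycerol, pentane overlay, 30 °C; AgNO3-impregnated silica
Reagents that add atoms: none
Why: Mg2+-assisted ionisation at C5 and return of diphosphate to C9 give the enzyme-bound tertiary allylic isomer 4, whose re-ionisation supplies the cisoid C5–C10–C9 allyl cation; the distal C3=C4 alkene then bonds through C4 to C5 (eleven-membered ring, cation at C3), a 1,3-hydride shift from C5 to C3 re-creates the allyl cation, the central C6=C11 alkene closes C5–C6 to leave the tertiary cation at C11, the ring alkene closes C10–C11 to put the charge on C9, and loss of a proton from C8 ends the cascade. The macrocycle has to close before the six-membered ring, because a start by C5–C6 bonding would leave C11 as a saturated CH once the seven-membered ring had formed, and the cyclobutane could then not close; the closest known reaction type is the diphosphate-triggered cation–alkene polycyclisation run by the longifolene and α-longipinene synthases of conifers. The six- and seven-membered rings are created together when the transannular C5–C6 bond divides the eleven-membered ring, and the four-membered ring closes by 4-exo attack of C10 on the C11 cation. C5, C6, C10 and C11 are set by the fold in which the active site holds the chain, the cis relationships being enforced by the transannular geometry and the absolute sense by the protein, so a synthase of the (5R,6R,10R,11S) series is required. The step needs C10–C11 instead of C9–C11 bonding (which leads on to longifolene) and proton loss from C8 instead of the C9 methyl; the substrate offers only its 2E,6E geometry and methyl pattern, so this selectivity rests on the enzyme, and co-formed hydrocarbons are removed on the silver-loaded silica.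

Step 4
Reactants: 5 α-longipinene
Product: 6 longipin-8-en-7-one (5S,6R,10R,11R)
Conditions: t-BuOOH (70% aq), Rh2(cap)4 (1 mol%), K2CO3, CH2Cl2, rt
Reagents that add atoms: tert-butyl hydroperoxide, CC(C)(C)OO
Why: Radical allylic oxidation of the kind that turns α-pinene into verbenone should take the ring methylene C7 to the ketone, because the C9 methyl is a primary position and the bridgehead C10–H is poorly aligned with the π system; no stereocentre is formed and the bridgeheads cannot epimerise.

Step 5
Reactants: 6 longipin-8-en-7-one
Product: 7 C3 alcohol 3-hydroxylongipin-8-en-7-one (either C3 epimer or the mixture)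
Conditions: P450-BM3 variant (picked from an active-site mutant panel for C3 oxidation; cell-free extract), NADP+ (cat.), D-glucose, glucose dehydrogenase, air, KPi pH 8.0, 2% DMSO, 25 °C
Reagents that add atoms: dioxygen, O=O
Why: P450-catalysed hydroxylation by hydrogen abstraction and oxygen rebound is established for unactivated methylenes of polycyclic terpenoid ketones; here the enone deactivates the bicyclic core, the variant is picked for attack at C3 and not at C1, C2 or the C9 methyl, and the configuration at C3 does not matter because this carbon becomes a ketone in the next step.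

Step 6
Reactants: 7 C3 alcohol
Product: 9 enedione longipina-1,8-diene-3,7-dione (5S,6R,10R,11R), via diketone 8 (not isolated)
Conditions: IBX (3 equiv), DMSO, 75 °C
Reagents that add atoms: none
Why: IBX first oxidises the secondary alcohol to diketone 8 and then dehydrogenates it (Nicolaou dehydrogenation); since C4 is quaternary the C3 ketone can enolise only towards C2, so the new alkene must lie between C1 and C2, and the C7 enone has no position left to desaturate.

Step 7
Reactants: 9 enedione
Product: 11 hydroxy diketone (1R)-1-hydroxylongipin-8-ene-3,7-dione, via boronate 10 (not isolated)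
Conditions: B2pin2 (1.1 equiv), CuCl (5 mol%), NaOtBu, (R)-1-[(S)-2-(diphenylphosphino)ferrocenyl]ethyldicyclohexylphosphine or its enantiomer (whichever gives 1R), MeOH, THF, 0 °C; then NaBO3·4H2O, THF/H2O, rt
Reagents that add atoms: bis(pinacolato)diboron, CC1(C)OB(OC1(C)C)B2OC(C)(C)C(C)(C)O2; sodium perborate, [Na+].[O-]OB=O
Why: Copper-catalysed conjugate borylation adds the boryl group to C1 of the disubstituted cycloheptenone, which should react far faster than the β,β-disubstituted C8=C9 enone, and perborate oxidises the C–B bond with retention; because the two faces of C1 differ only through the remote C7 carbonyl versus the C9 methyl, the chiral ligand and not the substrate is expected to fix the 1R configuration.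

Step 8
Reactants: 11 hydroxy diketone; 12 (E)-2-methylbut-2-enal (tiglic aldehyde)
Product: 14 hydroxy tiglate (1R,3R)-3-hydroxy-7-oxolongipin-8-en-1-yl (E)-2-methylbut-2-enoate, via hemiacetal 13 (not isolated)
Conditions: SmI2 (30 mol%), 12 (8 equiv), THF, −10 °C
Reagents that add atoms: (E)-2-methylbut-2-enal (compound 12), C/C=C(\C)C=O
Why: Evans–Tishchenko reaction, in which the samarium-bound hemiacetal 13 formed at the C1 oxygen hands its hydride to the C3 carbonyl through a six-membered transition state on the face that carries the C1 oxygen, so the new C3 hydroxyl is anti (trans, 3R) to it, the aldehyde carbon emerges as the C1 tiglate with its E alkene intact, and the two oxygens are told apart without protecting groups.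

Step 9
Reactants: 14 hydroxy tiglate; 15 3,3-dimethylacrylic acid
Product: 17 target (1R,3R,5S,6R,10R,11R)-3-(3-methylbut-2-enoyloxy)-7-oxolongipin-8-en-1-yl (E)-2-methylbut-2-enoate, via mixed anhydride 16 (not isolated)
Conditions: 15, 2,4,6-trichlorobenzoyl chloride, Et3N, THF, rt; then 14, DMAP, toluene, 60 °C
Reagents that add atoms: 3,3-dimethylacrylic acid (compound 15), CC(C)=CC(=O)O
Why: Yamaguchi esterification, in which DMAP transfers the senecioyl group of mixed anhydride 16 to the only free hydroxyl, the neopentyl C3–OH, for which this method is suited; no stereocentre is touched and the trans-1,3 arrangement should keep the C1 tiglate from migrating.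

Compound list
1 | (2E,6E)-farnesol | CC(C)=CCC/C(C)=C/CC/C(C)=C/CO | starting material
2 | (2E,6E)-farnesyl chloride | CC(C)=CCC/C(C)=C/CC/C(C)=C/CCl | intermediate
3 | (2E,6E)-farnesyl diphosphate (trisammonium salt, drawn as free acid) | CC(C)=CCC/C(C)=C/CC/C(C)=C/COP(=O)(O)OP(=O)(O)O | intermediate
4 | (6E)-nerolidyl diphosphate, enzyme-bound tertiary allylic isomer (carbinol configuration not assigned) | CC(C)=CCC/C(C)=C/CCC(C)(C=C)OP(=O)(O)OP(=O)(O)O | intermediate (not isolated)
5 | α-longipinene, (5R,6R,10R,11S) = (1R,2S,7R,8R)-2,6,6,9-tetramethyltricyclo[5.4.0.0^2,8]undec-9-ene | C1CCC(C)(C)[C@@H]2[C@H]3CC=C(C)[C@@H]2[C@]31C | intermediate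
6 | longipin-8-en-7-one, (5S,6R,10R,11R) | C1CCC(C)(C)[C@@H]2[C@H]3C(=O)C=C(C)[C@@H]2[C@]31C | intermediate
7 | 3-hydroxylongipin-8-en-7-one, (5S,6R,10R,11R), C3 open | C1CC(O)C(C)(C)[C@@H]2[C@H]3C(=O)C=C(C)[C@@H]2[C@]31C | intermediate
8 | longipin-8-ene-3,7-dione, (5S,6R,10R,11R) | C1CC(=O)C(C)(C)[C@@H]2[C@H]3C(=O)C=C(C)[C@@H]2[C@]31C | intermediate (not isolated)
9 | longipina-1,8-diene-3,7-dione, (5S,6R,10R,11R) | C1=CC(=O)C(C)(C)[C@@H]2[C@H]3C(=O)C=C(C)[C@@H]2[C@]31C | intermediate
10 | (1R)-1-(4,4,5,5-tetramethyl-1,3,2-dioxaborolan-2-yl)longipin-8-ene-3,7-dione, (1R,5S,6R,10R,11R) | CC1(C)OB(OC1(C)C)[C@@H]1CC(=O)C(C)(C)[C@@H]2[C@H]3C(=O)C=C(C)[C@@H]2[C@]31C | intermediate (not isolated)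
11 | (1R)-1-hydroxylongipin-8-ene-3,7-dione, (1R,5S,6R,10R,11R) | O[C@@H]1CC(=O)C(C)(C)[C@@H]2[C@H]3C(=O)C=C(C)[C@@H]2[C@]31C | intermediate
12 | (E)-2-methylbut-2-enal (tiglic aldehyde) | C/C=C(\C)C=O | starting material
13 | hemiacetal of 11 (at O1) with 12, hemiacetal carbon open, handled as its samarium alkoxide | C/C=C(\C)C(O)O[C@@H]1CC(=O)C(C)(C)[C@@H]2[C@H]3C(=O)C=C(C)[C@@H]2[C@]31C | intermediate (not isolated)
14 | (1R,3R)-3-hydroxy-7-oxolongipin-8-en-1-yl (E)-2-methylbut-2-enoate, (1R,3R,5S,6R,10R,11R) | C/C=C(\C)C(=O)O[C@@H]1C[C@@H](O)C(C)(C)[C@@H]2[C@H]3C(=O)C=C(C)[C@@H]2[C@]31C | intermediate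
15 | 3,3-dimethylacrylic acid (senecioic acid) | CC(C)=CC(=O)O | starting material
16 | 3-methylbut-2-enoic 2,4,6-trichlorobenzoic anhydride | CC(C)=CC(=O)OC(=O)c1c(Cl)cc(Cl)cc1Cl | intermediate (not isolated)
17 | CNP0277258.1, (1R,3R,5S,6R,10R,11R)-3-(3-methylbut-2-enoyloxy)-7-oxolongipin-8-en-1-yl (E)-2-methylbut-2-enoate | C/C=C(\C)C(=O)O[C@@H]1C[C@@H](OC(=O)C=C(C)C)C(C)(C)[C@@H]2[C@H]3C(=O)C=C(C)[C@@H]2[C@]31C | target

Total step count: 9. Longest linear sequence: 9 steps (1 to 17); 12 and 15 are bought.

Steps most likely to fail

Step 5. Oxygen rebound may occur at another C–H bond: C2 (the most exposed methylene), C1 or the allylic C9 methyl. Turnover with the compact polycyclic ketone may also be low. The fallback serves the case in which the panel offers C1 in place of C3 selectivity, and runs the relay from the other end. It sets out from 6. Hydroxylation at C1 gives 1-hydroxylongipin-8-en-7-one F1. IBX in DMSO at 75 °C takes it through longipin-8-ene-1,7-dione F2 to longipina-2,8-diene-1,7-dione F3. Copper-catalysed conjugate borylation with the ligand enantiomer chosen for 3R, then perborate oxidation, leads through the C3 boronate F4 to (3R)-3-hydroxylongipin-8-ene-1,7-dione F5. An Evans–Tishchenko reaction with 3-methylbut-2-enal (CC(C)=CC=O) passes through the hemiacetal F6 and gives the (3R)-senecioate with a free (1R)-hydroxyl F7; the hydride is delivered to C1 from the face of the C3 oxygen. Yamaguchi esterification with tiglic acid (C/C=C(\C)C(=O)O) through the mixed anhydride F8 comes back to the route at the target 17. A variant that attacks only C2 cannot be relayed in this way and would have to be replaced.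

Step 7. Facial discrimination at the neopentyl carbon C1 may be poor, since the ligand has to act against a hindered β-carbon, and slow addition may let borylation at C9 of the other enone compete. The fallback gives up asymmetric induction and relies on separation and recycling. It sets out from 9, which is borylated with an achiral CuCl/Xantphos catalyst and oxidised as before. Compound 11 is separated by chromatography from its epimer (1S)-1-hydroxylongipin-8-ene-3,7-dione F9. F9 is converted with MsCl/Et3N into the mesylate F10 (not isolated) and eliminated with DBU, which returns it to 9. The fallback rejoins the route at 11.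

Step 8. Hemiacetal formation or hydride transfer may be sluggish with the conjugated, α-branched aldehyde. The samarium alkoxide may also trigger acyl migration or retro-aldol opening of the β-hydroxy ketone, which would erode C1. The fallback uses a standard aldehyde partner and a short protecting-group detour. It sets out from 11. The Evans–Tishchenko reaction with 4-nitrobenzaldehyde (O=Cc1ccc(cc1)[N+](=O)[O-]) passes through the hemiacetal F11 and gives the (1R)-4-nitrobenzoate with free (3R)-hydroxyl F12. Yamaguchi senecioylation with 15 through 16 gives the mixed diester F13. K2CO3 in MeOH at 0 °C removes only the activated nitrobenzoate and gives F7. Tigloylation with tiglic acid through F8 comes back to the route at 17.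

Further compounds
F1 | step 5 | 1-hydroxylongipin-8-en-7-one (C1 open) | OC1CCC(C)(C)[C@@H]2[C@H]3C(=O)C=C(C)[C@@H]2[C@]31C
F2 | step 5 | longipin-8-ene-1,7-dione | O=C1CCC(C)(C)[C@@H]2[C@H]3C(=O)C=C(C)[C@@H]2[C@]31C
F3 | step 5 | longipina-2,8-diene-1,7-dione | O=C1C=CC(C)(C)[C@@H]2[C@H]3C(=O)C=C(C)[C@@H]2[C@]31C
F4 | step 5 | (3R)-3-(4,4,5,5-tetramethyl-1,3,2-dioxaborolan-2-yl)longipin-8-ene-1,7-dione | O=C1C[C@@H](B4OC(C)(C)C(C)(C)O4)C(C)(C)[C@@H]2[C@H]3C(=O)C=C(C)[C@@H]2[C@]31C
F5 | step 5 | (3R)-3-hydroxylongipin-8-ene-1,7-dione | O=C1C[C@@H](O)C(C)(C)[C@@H]2[C@H]3C(=O)C=C(C)[C@@H]2[C@]31C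
F6 | step 5 | hemiacetal of F5 (at O3) with 3-methylbut-2-enal | O=C1C[C@@H](OC(O)C=C(C)C)C(C)(C)[C@@H]2[C@H]3C(=O)C=C(C)[C@@H]2[C@]31C
F7 | step 5 | (1R,3R)-1-hydroxy-7-oxolongipin-8-en-3-yl 3-methylbut-2-enoate | O[C@@H]1C[C@@H](OC(=O)C=C(C)C)C(C)(C)[C@@H]2[C@H]3C(=O)C=C(C)[C@@H]2[C@]31C
F8 | step 5 | (E)-2-methylbut-2-enoic 2,4,6-trichlorobenzoic anhydride | C/C=C(\C)C(=O)OC(=O)c1c(Cl)cc(Cl)cc1Cl
F9 | step 7 | (1S)-1-hydroxylongipin-8-ene-3,7-dione | O[C@H]1CC(=O)C(C)(C)[C@@H]2[C@H]3C(=O)C=C(C)[C@@H]2[C@]31C
F10 | step 7 | (1S)-3,7-dioxolongipin-8-en-1-yl methanesulfonate | CS(=O)(=O)O[C@H]1CC(=O)C(C)(C)[C@@H]2[C@H]3C(=O)C=C(C)[C@@H]2[C@]31C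
F11 | step 8 | hemiacetal of 11 (at O1) with 4-nitrobenzaldehyde | O=[N+]([O-])c1ccc(cc1)C(O)O[C@@H]1CC(=O)C(C)(C)[C@@H]2[C@H]3C(=O)C=C(C)[C@@H]2[C@]31C
F12 | step 8 | (1R,3R)-3-hydroxy-7-oxolongipin-8-en-1-yl 4-nitrobenzoate | O=[N+]([O-])c1ccc(cc1)C(=O)O[C@@H]1C[C@@H](O)C(C)(C)[C@@H]2[C@H]3C(=O)C=C(C)[C@@H]2[C@]31C
F13 | step 8 | (1R,3R)-3-(3-methylbut-2-enoyloxy)-7-oxolongipin-8-en-1-yl 4-nitrobenzoate | O=[N+]([O-])c1ccc(cc1)C(=O)O[C@@H]1C[C@@H](OC(=O)C=C(C)C)C(C)(C)[C@@H]2[C@H]3C(=O)C=C(C)[C@@H]2[C@]31C
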